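**Retrosynthetic overview**

1. The target is a Δ4-oxocene (oxocene numbering: O1, C2 with the side chain, C7 with Br, C8 with Et; 2,8-cis). The enyne, the acetate and the bromide are installed last: Colvin homologation of a cross-metathesis enal, chelation-controlled allylation of the C-2 aldehyde, SN2 bromination of the C-7 carbinol.
2. Key disconnection: the two bonds that flank the O1–C2 unit, O1–C8 and C2–C3, are cut together. This leads back to an open-chain hydroxyacetate (glycolate) ester of an anti-1,2-diol monomesylate that carries a (Z)-allylic chloride.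
3. Enabling feature: O1, C2 and the exocyclic acetoxy carbon form a glycolic acid unit, and C7, next to C8, carries a heteroatom. A temporary lactone from the exocyclic carbon (as carboxyl) to an oxygen on C7 therefore gives a 1,4-dioxan-2-one (O1, C2, C=O, O, C7, C8) whose C-3 and C-6 are bridged by the C3–C6 (Z)-butenylene chain.
4. Ring order: the dioxanone closes first (O-alkylation, inversion at C8), then the oxocene (transannular C-alkylation of the lactone enolate), both in step 9. The lactone bridge is cut in step 10 and its carbon becomes the acetoxy carbon.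
5. Stereochemistry: C7 and C8 come from one Sharpless kinetic resolution. C8 is relayed by SN2 inversion, C2 by the bridge, the carbinol carbon by chelation control, and the C–Br centre by a second inversion.

Key step: step 9

Remark: racemic pent-1-en-3-ol, the TBS ether of propargyl alcohol, TBS-protected glycolic acid, allyltributylstannane and crotonaldehyde are taken as commercial; the sense of step 1 (fast (S)-enantiomer with the L-(+)-tartrate, erythro product) is assumed from the general behaviour of 1-alken-3-ols.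

**Route**

Step 1
Reactants: 1 rac-pent-1-en-3-ol
Product: 2 (2R,3S)-1,2-epoxypentan-3-ol
Conditions: Ti(OiPr)4 (cat.), L-(+)-diisopropyl tartrate, t-BuOOH (0.6 equiv), 4 Å MS, CH2Cl2, −20 °C
Reagents that add atoms: tert-butyl hydroperoxide, CC(C)(C)OO
Why: Sharpless kinetic resolution, in which the (S)-enantiomer of 1 should be epoxidised much faster with the L-(+)-tartrate and on the face that gives the erythro (anti) epoxy alcohol, so that both stereocentres of 2 are set by the catalyst reinforced by the carbinol centre while unreacted (R)-1 is separated.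

Step 2
Reactants: 2 (2R,3S)-1,2-epoxypentan-3-ol
Product: 3 (1S)-1-[(2R)-oxiran-2-yl]propyl methanesulfonate
Conditions: MeSO2Cl, Et3N, CH2Cl2, 0 °C
Reagents that add atoms: methanesulfonyl chloride, CS(=O)(=O)Cl
Why: O-sulfonylation of the secondary alcohol touches neither stereocentre and installs the group that protects this oxygen now and leaves in step 9.

Step 3
Reactants: 3 (1S)-1-[(2R)-oxiran-2-yl]propyl methanesulfonate; 4 tert-butyldimethyl(prop-2-yn-1-yloxy)silane
Product: 5 (3S,4R)-8-[(tert-butyldimethylsilyl)oxy]-4-hydroxyoct-6-yn-3-yl methanesulfonate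
Conditions: 4, n-BuLi, THF, −78 °C; BF3·OEt2; then 3, −78 °C
Reagents that add atoms: none
Why: Yamaguchi-type alkynylation, in which the BF3-activated terminal epoxide should be opened by the lithium acetylide in an SN2 reaction at its unsubstituted carbon (the internal carbon is hindered and deactivated by the neighbouring sulfonyloxy group), so that no stereocentre is touched and the sulfonate survives at −78 °C.

Step 4
Reactants: 5 (3S,4R)-8-[(tert-butyldimethylsilyl)oxy]-4-hydroxyoct-6-yn-3-yl methanesulfonate
Product: 6 (3S,4R,6Z)-8-[(tert-butyldimethylsilyl)oxy]-4-hydroxyoct-6-en-3-yl methanesulfonate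
Conditions: H2 (1 atm), Pd/CaCO3 poisoned with Pb(OAc)2, quinoline, EtOAc, rt
Reagents that add atoms: none
Why: Lindlar semi-hydrogenation adds H2 syn to the alkyne and should stop at the (Z)-alkene.

Step 5
Reactants: 6 (3S,4R,6Z)-8-[(tert-butyldimethylsilyl)oxy]-4-hydroxyoct-6-en-3-yl methanesulfonate
Product: 7 (3S,4R,6Z)-4,8-dihydroxyoct-6-en-3-yl methanesulfonate
Conditions: HF·pyridine, THF, 0 °C → rt
Reagents that add atoms: none
Why: Fluoride desilylation under acidic conditions should free the allylic alcohol without base, which would close the hydroxy mesylate to an epoxide.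

Step 6
Reactants: 7 (3S,4R,6Z)-4,8-dihydroxyoct-6-en-3-yl methanesulfonate
Product: 8 (3S,4R,6Z)-8-chloro-4-hydroxyoct-6-en-3-yl methanesulfonate
Conditions: N-chlorosuccinimide, Me2S, CH2Cl2, −20 → 0 °C
Reagents that add atoms: N-chlorosuccinimide, O=C1CCC(=O)N1Cl
Why: Corey–Kim chlorination, in which both hydroxyl groups form alkoxysulfonium salts but only the allylic one should be displaced by chloride at 0 °C (SN2, alkene geometry kept), the saturated secondary alcohol being returned on work-up.

Step 7
Reactants: 8 (3S,4R,6Z)-8-chloro-4-hydroxyoct-6-en-3-yl methanesulfonate; 9 [(tert-butyldimethylsilyl)oxy]acetic acid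
Product: 10 (3S,4R,6Z)-8-chloro-3-[(methylsulfonyl)oxy]oct-6-en-4-yl [(tert-butyldimethylsilyl)oxy]acetate
Conditions: N,N'-dicyclohexylcarbodiimide, 4-(dimethylamino)pyridine (cat.), CH2Cl2, 0 °C
Reagents that add atoms: none
Why: Steglich esterification acylates the secondary alcohol at oxygen, so the carbinol configuration should be retained.

Step 8
Reactants: 10 (3S,4R,6Z)-8-chloro-3-[(methylsulfonyl)oxy]oct-6-en-4-yl [(tert-butyldimethylsilyl)oxy]acetate
Product: 11 (3S,4R,6Z)-8-chloro-3-[(methylsulfonyl)oxy]oct-6-en-4-yl hydroxyacetate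
Conditions: HF·pyridine, THF, 0 °C
Reagents that add atoms: none
Why: Acidic fluoride desilylation should free the glycolate hydroxyl while the ester, the mesylate and the allylic chloride, all base-sensitive, stay intact.

Step 9
Reactants: 11 (3S,4R,6Z)-8-chloro-3-[(methylsulfonyl)oxy]oct-6-en-4-yl hydroxyacetate
Product: 13 (1R,3Z,6R,10R)-10-ethyl-7,9-dioxabicyclo[4.2.2]dec-3-en-8-one, via dioxanone 12 (not isolated)
Conditions: KN(SiMe3)2 (1.05 equiv), THF (0.005 M), −78 → 0 °C; then KN(SiMe3)2 (1.2 equiv), −78 → −20 °C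
Reagents that add atoms: none
Why: Proposed new method: the first charge of base gives the glycolate alkoxide, which should displace the neighbouring secondary mesylate in a 6-exo-tet Williamson reaction (SN2, inversion of the (S)-sulfonate carbon to the (R)-ether carbon) and close the 1,4-dioxan-2-one 12; the second charge should form the potassium enolate at C-3 of 12, whose α-carbon should displace the primary (Z)-allylic chloride of the C-6 side chain in an 8-exo-tet SN2 reaction that bridges C-3 and C-6 and thereby closes the oxocene. The closest known reaction types are the cyclisation of such hydroxy esters to dioxanones, the C-alkylation of 1,4-dioxan-2-one (glycolate lactone) enolates by allylic halides and the intramolecular amide enolate alkylation that closes Δ4-oxocenes from open-chain α-alkoxy amides bearing a (Z)-allylic chloride; new are the one-flask union and the transannular course of the second alkylation. The bridgehead stereocentre C-1 of 13 is dictated by the tether, since the four-carbon chain on C-6 can reach only the enolate face cis to itself, which places the carboxyl carbon and the ester oxygen on the same face of the oxocene as the ethyl group set by the inversion (the future 2,8-cis pattern). The step needs O-alkylation at the mesylate carbon before anything happens at the allylic chloride (a six-membered transition state against a nine-membered one, and only one equivalent of base in the first charge), SN2 rather than SN2′ attack in the C-alkylation (primary chloride on a (Z)-alkene, as in the open-chain precedent; the SN2′ mode would give a vinyl-substituted bicyclo[2.2.2] lactone and is the main risk) and cyclisation rather than oligomerisation (high dilution).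

Step 10
Reactants: 13 (1R,3Z,6R,10R)-10-ethyl-7,9-dioxabicyclo[4.2.2]dec-3-en-8-one
Product: 14 (2R,4Z,7R,8R)-8-ethyl-7-hydroxy-N-methoxy-N-methyl-3,6,7,8-tetrahydro-2H-oxocine-2-carboxamide
Conditions: MeNH(OMe)·HCl, i-PrMgCl, THF, −20 → 0 °C
Reagents that add atoms: N,O-dimethylhydroxylamine hydrochloride, CNOC.Cl
Why: Weinreb amide formation by aminolysis of the lactone with the chloromagnesium amide cleaves the acyl–oxygen bond, so the bridge should be removed with retention at the liberated carbinol carbon and without enolising the α-alkoxy centre.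

Step 11
Reactants: 14 (2R,4Z,7R,8R)-8-ethyl-7-hydroxy-N-methoxy-N-methyl-3,6,7,8-tetrahydro-2H-oxocine-2-carboxamide
Product: 15 (2R,4Z,7S,8R)-7-bromo-8-ethyl-N-methoxy-N-methyl-3,6,7,8-tetrahydro-2H-oxocine-2-carboxamide
Conditions: CBr4, P(n-C8H17)3, toluene, 70 °C
Reagents that add atoms: carbon tetrabromide, BrC(Br)(Br)Br
Why: Appel-type bromination, in which bromide should displace the alkoxyphosphonium group in an SN2 reaction with inversion and so turn the (R)-carbinol into the (S)-bromide; the cis amide cannot reach the rear face of this carbon and so cannot interfere.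

Step 12
Reactants: 15 (2R,4Z,7S,8R)-7-bromo-8-ethyl-N-methoxy-N-methyl-3,6,7,8-tetrahydro-2H-oxocine-2-carboxamide
Product: 16 (2R,4Z,7S,8R)-7-bromo-8-ethyl-3,6,7,8-tetrahydro-2H-oxocine-2-carbaldehyde
Conditions: i-Bu2AlH, THF, −78 °C
Reagents that add atoms: none
Why: Partial reduction of the Weinreb amide, whose chelated tetrahedral aluminium intermediate should hold at −78 °C and release the aldehyde only on work-up, the secondary bromide being inert at this temperature.

Step 13
Reactants: 16 (2R,4Z,7S,8R)-7-bromo-8-ethyl-3,6,7,8-tetrahydro-2H-oxocine-2-carbaldehyde; 17 allyltributylstannane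
Product: 18 (1R)-1-[(2R,4Z,7S,8R)-7-bromo-8-ethyl-3,6,7,8-tetrahydro-2H-oxocin-2-yl]but-3-en-1-ol
Conditions: MgBr2·OEt2, CH2Cl2, −78 °C; then 17, −78 → −20 °C
Reagents that add atoms: none
Why: Chelation-controlled allylstannane addition, in which MgBr2 ties the aldehyde oxygen to the ring oxygen and the stannane should add to the face of this Cram chelate opposite the ring methylene, giving the syn (threo) arrangement of the new carbinol and the ring ether carbon, that is the (R)-carbinol.

Step 14
Reactants: 18 (1R)-1-[(2R,4Z,7S,8R)-7-bromo-8-ethyl-3,6,7,8-tetrahydro-2H-oxocin-2-yl]but-3-en-1-ol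
Product: 19 (1R)-1-[(2R,4Z,7S,8R)-7-bromo-8-ethyl-3,6,7,8-tetrahydro-2H-oxocin-2-yl]but-3-en-1-yl acetate
Conditions: Ac2O, pyridine, 4-(dimethylamino)pyridine (cat.), CH2Cl2, 0 °C → rt
Reagents that add atoms: acetic anhydride, CC(=O)OC(C)=O
Why: Nucleophile-catalysed O-acetylation should proceed with retention at the carbinol carbon.

Step 15
Reactants: 19 (1R)-1-[(2R,4Z,7S,8R)-7-bromo-8-ethyl-3,6,7,8-tetrahydro-2H-oxocin-2-yl]but-3-en-1-yl acetate; 20 (E)-but-2-enal
Product: 21 (1R,3E)-1-[(2R,4Z,7S,8R)-7-bromo-8-ethyl-3,6,7,8-tetrahydro-2H-oxocin-2-yl]-5-oxopent-3-en-1-yl acetate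
Conditions: second-generation Grubbs catalyst (5 mol %), 20 (5 equiv), CH2Cl2, 40 °C
Reagents that add atoms: none
Why: Olefin cross-metathesis of the monosubstituted alkene with the enal should give the conjugated (E)-enal under thermodynamic control, while the ring (Z)-alkene is expected to be spared because oxocenes of this kind are formed rather than opened under metathesis conditions.

Step 16
Reactants: 21 (1R,3E)-1-[(2R,4Z,7S,8R)-7-bromo-8-ethyl-3,6,7,8-tetrahydro-2H-oxocin-2-yl]-5-oxopent-3-en-1-yl acetate
Product: 22 (1R,3E)-1-[(2R,4Z,7S,8R)-7-bromo-8-ethyl-3,6,7,8-tetrahydro-2H-oxocin-2-yl]hex-3-en-5-yn-1-yl acetate (target)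
Conditions: Me3SiCHN2, n-BuLi, THF, −78 °C; then 21, −78 → 0 °C
Reagents that add atoms: (trimethylsilyl)diazomethane, C[Si](C)(C)C=[N+]=[N-]
Why: Colvin homologation, in which lithiated (trimethylsilyl)diazomethane adds to the aldehyde, Peterson-type loss of silanolate and loss of N2 give an alkylidene carbene, and its 1,2-hydrogen shift should give the terminal alkyne without touching the (E)-alkene, the acetate or the stereocentres.

**Compound list**

1 | rac-pent-1-en-3-ol | C=CC(O)CC | starting material
2 | (2R,3S)-1,2-epoxypentan-3-ol | CC[C@H](O)[C@H]1CO1 | intermediate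
3 | (1S)-1-[(2R)-oxiran-2-yl]propyl methanesulfonate | CC[C@H](OS(C)(=O)=O)[C@H]1CO1 | intermediate
4 | tert-butyldimethyl(prop-2-yn-1-yloxy)silane | C#CCO[Si](C)(C)C(C)(C)C | starting material
5 | (3S,4R)-8-[(tert-butyldimethylsilyl)oxy]-4-hydroxyoct-6-yn-3-yl methanesulfonate | CC[C@H](OS(C)(=O)=O)[C@H](O)CC#CCO[Si](C)(C)C(C)(C)C | intermediate
6 | (3S,4R,6Z)-8-[(tert-butyldimethylsilyl)oxy]-4-hydroxyoct-6-en-3-yl methanesulfonate | CC[C@H](OS(C)(=O)=O)[C@H](O)C/C=C\CO[Si](C)(C)C(C)(C)C | intermediate
7 | (3S,4R,6Z)-4,8-dihydroxyoct-6-en-3-yl methanesulfonate | CC[C@H](OS(C)(=O)=O)[C@H](O)C/C=C\CO | intermediate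
8 | (3S,4R,6Z)-8-chloro-4-hydroxyoct-6-en-3-yl methanesulfonate | CC[C@H](OS(C)(=O)=O)[C@H](O)C/C=C\CCl | intermediate
9 | [(tert-butyldimethylsilyl)oxy]acetic acid | OC(=O)CO[Si](C)(C)C(C)(C)C | starting material
10 | (3S,4R,6Z)-8-chloro-3-[(methylsulfonyl)oxy]oct-6-en-4-yl [(tert-butyldimethylsilyl)oxy]acetate | CC[C@H](OS(C)(=O)=O)[C@H](OC(=O)CO[Si](C)(C)C(C)(C)C)C/C=C\CCl | intermediate
11 | (3S,4R,6Z)-8-chloro-3-[(methylsulfonyl)oxy]oct-6-en-4-yl hydroxyacetate | CC[C@H](OS(C)(=O)=O)[C@H](OC(=O)CO)C/C=C\CCl | intermediate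
12 | (5R,6R)-6-[(2Z)-4-chlorobut-2-en-1-yl]-5-ethyl-1,4-dioxan-2-one | CC[C@H]1OCC(=O)O[C@@H]1C/C=C\CCl | intermediate
13 | (1R,3Z,6R,10R)-10-ethyl-7,9-dioxabicyclo[4.2.2]dec-3-en-8-one | CC[C@H]1O[C@@H]2C/C=C\C[C@H]1OC2=O | intermediate
14 | (2R,4Z,7R,8R)-8-ethyl-7-hydroxy-N-methoxy-N-methyl-3,6,7,8-tetrahydro-2H-oxocine-2-carboxamide | CC[C@H]1O[C@@H](C(=O)N(C)OC)C/C=C\C[C@H]1O | intermediate
15 | (2R,4Z,7S,8R)-7-bromo-8-ethyl-N-methoxy-N-methyl-3,6,7,8-tetrahydro-2H-oxocine-2-carboxamide | CC[C@H]1O[C@@H](C(=O)N(C)OC)C/C=C\C[C@@H]1Br | intermediate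
16 | (2R,4Z,7S,8R)-7-bromo-8-ethyl-3,6,7,8-tetrahydro-2H-oxocine-2-carbaldehyde | CC[C@H]1O[C@@H](C=O)C/C=C\C[C@@H]1Br | intermediate
17 | allyltributylstannane | C=CC[Sn](CCCC)(CCCC)CCCC | starting material
18 | (1R)-1-[(2R,4Z,7S,8R)-7-bromo-8-ethyl-3,6,7,8-tetrahydro-2H-oxocin-2-yl]but-3-en-1-ol | CC[C@H]1O[C@@H]([C@H](O)CC=C)C/C=C\C[C@@H]1Br | intermediate
19 | (1R)-1-[(2R,4Z,7S,8R)-7-bromo-8-ethyl-3,6,7,8-tetrahydro-2H-oxocin-2-yl]but-3-en-1-yl acetate | CC[C@H]1O[C@@H]([C@H](OC(C)=O)CC=C)C/C=C\C[C@@H]1Br | intermediate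
20 | (E)-but-2-enal | C/C=C/C=O | starting material
21 | (1R,3E)-1-[(2R,4Z,7S,8R)-7-bromo-8-ethyl-3,6,7,8-tetrahydro-2H-oxocin-2-yl]-5-oxopent-3-en-1-yl acetate | CC[C@H]1O[C@@H]([C@H](OC(C)=O)C/C=C/C=O)C/C=C\C[C@@H]1Br | intermediate
22 | (1R,3E)-1-[(2R,4Z,7S,8R)-7-bromo-8-ethyl-3,6,7,8-tetrahydro-2H-oxocin-2-yl]hex-3-en-5-yn-1-yl acetate | C#C/C=C/C[C@@H](OC(C)=O)[C@H]1C/C=C\C[C@H](Br)[C@@H](CC)O1 | target

**Step count and risks**

Total step count: 16. Longest linear sequence: 16 steps (1 → 22).

Steps most likely to fail: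

Step 9 (proposed new method). The transannular C-alkylation may take the SN2′ course to a bicyclo[2.2.2] lactone, the lactone enolate may fragment before it alkylates, or intermolecular alkylation may win. In the first stage, sulfonyl transfer or elimination may compete with the etherification. Fallback with known chemistry, setting out from 12 and returning at 16: the sequence is stopped after the first charge of base and 12 is isolated. Aminolysis with Me2NH·HCl and AlMe3 should open the lactone to the open-chain amide 2-{[(3R,4R,6Z)-8-chloro-4-hydroxyoct-6-en-3-yl]oxy}-N,N-dimethylacetamide F1. Silylation with t-BuMe2SiOSO2CF3 and 2,6-lutidine should give 2-{[(3R,4R,6Z)-4-[(tert-butyldimethylsilyl)oxy]-8-chlorooct-6-en-3-yl]oxy}-N,N-dimethylacetamide F2. The intramolecular amide enolate alkylation established for such open-chain (Z)-allylic chlorides (KN(SiMe3)2, THF), which favours the 2,8-cis ring, should close (2R,4Z,7R,8R)-7-[(tert-butyldimethylsilyl)oxy]-8-ethyl-N,N-dimethyl-3,6,7,8-tetrahydro-2H-oxocine-2-carboxamide F3. Desilylation with n-Bu4NF should give (2R,4Z,7R,8R)-8-ethyl-7-hydroxy-N,N-dimethyl-3,6,7,8-tetrahydro-2H-oxocine-2-carboxamide F4. CBr4 and P(n-C8H17)3 should then give, with inversion, (2R,4Z,7S,8R)-7-bromo-8-ethyl-N,N-dimethyl-3,6,7,8-tetrahydro-2H-oxocine-2-carboxamide F5, and Cp2Zr(H)Cl should reduce the tertiary amide to aldehyde 16.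

Step 11. The alkoxyphosphonium intermediate may eliminate, or the ring oxygen may participate and give retention or ring contraction instead of clean inversion; the hydroxy amide may also relactonise on heating. Fallback setting out from 14 and returning at 15: the leaving group is made in a separate, cold step. ClCH2SO2Cl and pyridine should give (2R,4Z,7R,8R)-8-ethyl-2-[methoxy(methyl)carbamoyl]-3,6,7,8-tetrahydro-2H-oxocin-7-yl chloromethanesulfonate F6, which LiBr in DMF should displace by SN2 with inversion to give 15.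

Step 13. Chelation between the aldehyde and the ring oxygen may be incomplete, giving poor facial selectivity, and the α-alkoxy aldehyde may epimerise. Fallback setting out from 15 and returning at 18: the carbinol centre is set by reduction instead of addition. CH2=CHCH2MgBr (THF, −78 °C) should convert the Weinreb amide into 1-[(2R,4Z,7S,8R)-7-bromo-8-ethyl-3,6,7,8-tetrahydro-2H-oxocin-2-yl]but-3-en-1-one F7, and LiBH(s-Bu)3 at −78 °C should reduce this α-alkoxy ketone under Felkin–Anh control (hydride anti to the ring C–O bond) to the same syn carbinol 18.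

Further compounds
F1 | step 9 | 2-{[(3R,4R,6Z)-8-chloro-4-hydroxyoct-6-en-3-yl]oxy}-N,N-dimethylacetamide | CC[C@@H](OCC(=O)N(C)C)[C@H](O)C/C=C\CCl
F2 | step 9 | 2-{[(3R,4R,6Z)-4-[(tert-butyldimethylsilyl)oxy]-8-chlorooct-6-en-3-yl]oxy}-N,N-dimethylacetamide | CC[C@@H](OCC(=O)N(C)C)[C@H](O[Si](C)(C)C(C)(C)C)C/C=C\CCl
F3 | step 9 | (2R,4Z,7R,8R)-7-[(tert-butyldimethylsilyl)oxy]-8-ethyl-N,N-dimethyl-3,6,7,8-tetrahydro-2H-oxocine-2-carboxamide | CC[C@H]1O[C@@H](C(=O)N(C)C)C/C=C\C[C@H]1O[Si](C)(C)C(C)(C)C
F4 | step 9 | (2R,4Z,7R,8R)-8-ethyl-7-hydroxy-N,N-dimethyl-3,6,7,8-tetrahydro-2H-oxocine-2-carboxamide | CC[C@H]1O[C@@H](C(=O)N(C)C)C/C=C\C[C@H]1O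
F5 | step 9 | (2R,4Z,7S,8R)-7-bromo-8-ethyl-N,N-dimethyl-3,6,7,8-tetrahydro-2H-oxocine-2-carboxamide | CC[C@H]1O[C@@H](C(=O)N(C)C)C/C=C\C[C@@H]1Br
F6 | step 11 | (2R,4Z,7R,8R)-8-ethyl-2-[methoxy(methyl)carbamoyl]-3,6,7,8-tetrahydro-2H-oxocin-7-yl chloromethanesulfonate | CC[C@H]1O[C@@H](C(=O)N(C)OC)C/C=C\C[C@H]1OS(=O)(=O)CCl
F7 | step 13 | 1-[(2R,4Z,7S,8R)-7-bromo-8-ethyl-3,6,7,8-tetrahydro-2H-oxocin-2-yl]but-3-en-1-one | CC[C@H]1O[C@@H](C(=O)CC=C)C/C=C\C[C@@H]1Br
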